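**Plan**

- Retrosynthesis: the propanoic acid arm is removed first (ester cleavage, benzylic C–Ph by conjugate arylation, Cα=Cβ by Wittig olefination, C8–CHO by formylation). Ring A is then cut at C4a–C8a, C5–C6 and C7–C8.
- Enabling feature: in ring A, C5, C7 and C8a carry oxygen while C4a, C6 and C8 carry carbon or hydrogen, in strict alternation. This is the pattern of three alkoxyalkynes joined head to tail, and the C8≡C8a and C4a≡C5 units are already linked through O1–C2–C3–C4 of ring C.
- Forward order: the O1–C2–C3–C4 chain is made first, an ethynyl ether is placed on O1 and a methoxy ynone on C4. One rhodium-catalysed [2+2+2] reaction with 1-methoxy-5-methylhex-4-en-1-yne then closes ring C and ring A together, and the C8 side chain follows.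
- Stereochemistry: C2 and C3 (cis) come from an Evans syn-aldol of the (R)-benzyloxazolidinone propionimide with acetaldehyde and are carried through unchanged. The benzylic centre (R) comes from a rhodium/chiral-diene 1,4-addition of phenylboronic acid.
- The C5 oxygen travels as a methyl ether and is freed after ring formation by chelation-controlled BCl3 demethylation.

Key step: step 10

Remark on the chemistry: the C5 oxygen is introduced with lithium methoxyacetylide (LiC≡COMe), an established reagent, so ring A first appears as its 5,7-dimethyl ether. A silyl ether at C5 would need a lithiated silyloxyacetylene, for which no reliable preparation is assumed.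

**Route**

Step 1
Reactants: 1 (R)-4-benzyl-3-propionyloxazolidin-2-one; 2 acetaldehyde
Product: 3 (4R)-4-benzyl-3-[(2R,3S)-3-hydroxy-2-methylbutanoyl]oxazolidin-2-one
Conditions: Bu2BOTf, i-Pr2NEt, CH2Cl2, 0 °C; 2, −78 to 0 °C; then pH 7 buffer, MeOH, 30% H2O2
Reagents that add atoms: none
Why: Evans boron syn-aldol, in which the (Z)-boron enolate reacts through a Zimmerman–Traxler chair on the face left open by the benzyl group of the auxiliary, so that the (2R,3S) syn adduct (future C3 and C2 of the chromanone) should form.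

Step 2
Reactants: 3 (4R)-4-benzyl-3-[(2R,3S)-3-hydroxy-2-methylbutanoyl]oxazolidin-2-one
Product: 4 (2S,3S)-2-methylbutane-1,3-diol
Conditions: LiBH4, MeOH (1 equiv), Et2O, 0 °C
Reagents that add atoms: none
Why: Reductive cleavage of the N-acyloxazolidinone by LiBH4 should give the primary alcohol and release the auxiliary without touching either stereocentre (the descriptor at C2 changes only through CIP priorities).

Step 3
Reactants: 4 (2S,3S)-2-methylbutane-1,3-diol
Product: 5 (2S,3S)-4-[(tert-butyldiphenylsilyl)oxy]-3-methylbutan-2-ol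
Conditions: t-BuPh2SiCl, imidazole, CH2Cl2, 0 °C
Reagents that add atoms: tert-butylchlorodiphenylsilane, CC(C)(C)[Si](Cl)(c1ccccc1)c1ccccc1
Why: Silylation with the bulky chlorosilane is selective for the primary hydroxyl, and the tert-butyldiphenylsilyl group is chosen because it migrates least under the strongly basic conditions of the next step.

Step 4
Reactants: 5 (2S,3S)-4-[(tert-butyldiphenylsilyl)oxy]-3-methylbutan-2-ol; 6 trichloroethylene
Product: 9 tert-butyl{[(2S,3S)-3-(ethynyloxy)-2-methylbutyl]oxy}diphenylsilane, via dichlorovinyl ether 7 (not isolated), via lithium alkynyl ether 8 (not isolated)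
Conditions: KH, THF, 0 °C to rt; 6, −50 °C to rt; n-BuLi (2.4 equiv), −78 to −40 °C; MeOH, −78 °C
Reagents that add atoms: none
Why: Dichlorovinyl ether route to alkynyl ethers, in which the potassium alkoxide adds to dichloroacetylene formed in situ from trichloroethylene, n-BuLi then effects elimination and chlorine–lithium exchange, and protonation gives the terminal ynol ether with the C–O stereocentre untouched.

Step 5
Reactants: 9 tert-butyl{[(2S,3S)-3-(ethynyloxy)-2-methylbutyl]oxy}diphenylsilane
Product: 10 (2S,3S)-3-(ethynyloxy)-2-methylbutan-1-ol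
Conditions: Bu4NF, THF, 0 °C
Reagents that add atoms: none
Why: Fluoride desilylation is basic and non-acidic, conditions under which alkynyl ethers (labile only to acid and heat) should survive.

Step 6
Reactants: 10 (2S,3S)-3-(ethynyloxy)-2-methylbutan-1-ol
Product: 11 (2R,3S)-3-(ethynyloxy)-2-methylbutanal
Conditions: Dess–Martin periodinane, NaHCO3, CH2Cl2, 0 °C; solution used directly
Reagents that add atoms: none
Why: Buffered Dess–Martin oxidation avoids both acid (hydration of the ynol ether) and amine base (epimerisation at C2 or β-elimination of the ynolate leaving group).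

Step 7
Reactants: 11 (2R,3S)-3-(ethynyloxy)-2-methylbutanal; 12 2-chloro-1,1-dimethoxyethane
Product: 14 (3RS,4S,5S)-5-(ethynyloxy)-1-methoxy-4-methylhex-1-yn-3-ol, via lithium methoxyacetylide 13 (not isolated)
Conditions: 12, LiNEt2 (3 equiv per 12, from Et2NH and n-BuLi), THF, 0 °C; then 11, −78 °C; aq. NaHCO3
Reagents that add atoms: none
Why: Threefold base-induced elimination of the chloroacetal gives LiC≡COMe, whose 1,2-addition to the aldehyde at −78 °C should outrun enolisation, and the new carbinol centre is formed unselectively because it is removed in the next step.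

Step 8
Reactants: 14 (3RS,4S,5S)-5-(ethynyloxy)-1-methoxy-4-methylhex-1-yn-3-ol
Product: 15 (4R,5S)-5-(ethynyloxy)-1-methoxy-4-methylhex-1-yn-3-one
Conditions: Dess–Martin periodinane, NaHCO3, CH2Cl2, 0 °C; filtered through basic alumina and used at once
Reagents that add atoms: none
Why: Dess–Martin oxidation of a secondary propargylic alcohol under buffered, non-basic conditions should give the push–pull methoxy ynone without Meyer–Schuster rearrangement or epimerisation at C4.

Step 9
Reactants: 12 2-chloro-1,1-dimethoxyethane; 16 prenyl bromide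
Product: 18 1-methoxy-5-methylhex-4-en-1-yne, via sodium methoxyacetylide 17 (not isolated)
Conditions: NaNH2 (3 equiv), liq. NH3, −35 °C; then 16, −35 °C
Reagents that add atoms: none
Why: Elimination of the chloroacetal with NaNH2 gives NaC≡COMe, which should be alkylated at carbon by the primary allylic bromide in an SN2 reaction, the classical route to 1-alkoxyalk-1-ynes.

Step 10
Reactants: 15 (4R,5S)-5-(ethynyloxy)-1-methoxy-4-methylhex-1-yn-3-one; 18 1-methoxy-5-methylhex-4-en-1-yne
Product: 19 (2S,3R)-5,7-dimethoxy-2,3-dimethyl-6-(3-methylbut-2-en-1-yl)chroman-4-one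
Conditions: [Rh(cod)2]BF4 (10 mol%), rac-BINAP (10 mol%), H2 then Ar; 18 (3 equiv), CH2Cl2, 0 °C to rt, slow addition of 15
Reagents that add atoms: none
Why: Proposed new method: monovalent rhodium should bind both alkynes of 15 and couple them oxidatively to a trivalent rhodacyclopentadiene (bond C4a–C8a), which inserts 18 and undergoes reductive elimination (bonds C5–C6 and C7–C8). The closest known reaction type is the cationic rhodium/bisphosphine-catalysed [2+2+2] cycloaddition of tethered 1,6- and 1,7-diynes with monoalkynes, including alkynyl ethers and ynamides; a set of three oxygenated alkynes, one of them an alkoxy ynone, has not been shown. Ring C closes as the six-membered ring of the 1,7-diyne in the oxidative coupling, and ring A closes by alkyne insertion and reductive elimination, a formal cyclotrimerisation. No stereocentre is formed; C2 and C3 are spectators, and the neutral aprotic medium should avoid enolisation at C3 and β-elimination of the ynolate. The step needs the head-to-tail orientation of 18 (prenyl carbon to C5, methoxy carbon to C8), which is expected because each new bond joins an oxygen-bearing carbon to a carbon β to oxygen and the smaller methoxy end lies next to the unsubstituted C8; this regiochemistry is not assured and is to be proven by HMBC and NOE correlations. Cross-cycloaddition over homo-coupling is favoured by excess 18 and slow addition of 15, and working at or below room temperature should prevent retro-ene loss of ketene from the secondary alkynyl ether.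

Step 11
Reactants: 19 (2S,3R)-5,7-dimethoxy-2,3-dimethyl-6-(3-methylbut-2-en-1-yl)chroman-4-one
Product: 20 (2S,3R)-5-hydroxy-7-methoxy-2,3-dimethyl-6-(3-methylbut-2-en-1-yl)chroman-4-one
Conditions: BCl3 (1.2 equiv), CH2Cl2, −78 to −20 °C; cold aq. NaHCO3
Reagents that add atoms: none
Why: Chelation-controlled demethylation, in which BCl3 bridges the C4 carbonyl and the peri 5-methoxy group so that chloride removes only that methyl, while the low temperature should spare the 7-methoxy group, the prenyl alkene and C3.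

Step 12
Reactants: 20 (2S,3R)-5-hydroxy-7-methoxy-2,3-dimethyl-6-(3-methylbut-2-en-1-yl)chroman-4-one
Product: 21 (2S,3R)-5-hydroxy-7-methoxy-2,3-dimethyl-6-(3-methylbut-2-en-1-yl)-4-oxochromane-8-carbaldehyde
Conditions: POCl3, DMF, MeCN, 0 °C to rt; aq. NaOAc
Reagents that add atoms: N,N-dimethylformamide, CN(C)C=O; water, O
Why: Vilsmeier–Haack formylation at C8, the only free ring position, which is para to the 5-hydroxyl and ortho to O1 and the 7-methoxy group, so that the arene should react faster than the hydrogen-bonded ketone or the prenyl alkene.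

Step 13
Reactants: 21 (2S,3R)-5-hydroxy-7-methoxy-2,3-dimethyl-6-(3-methylbut-2-en-1-yl)-4-oxochromane-8-carbaldehyde; 22 methyl (triphenylphosphoranylidene)acetate
Product: 23 methyl (E)-3-[(2S,3R)-5-hydroxy-7-methoxy-2,3-dimethyl-6-(3-methylbut-2-en-1-yl)-4-oxochroman-8-yl]prop-2-enoate
Conditions: toluene, 70 °C
Reagents that add atoms: none
Why: Wittig olefination with a stabilised ylide should give the (E)-enoate under neutral conditions that leave C3 and ring C intact.

Step 14
Reactants: 23 methyl (E)-3-[(2S,3R)-5-hydroxy-7-methoxy-2,3-dimethyl-6-(3-methylbut-2-en-1-yl)-4-oxochroman-8-yl]prop-2-enoate; 24 phenylboronic acid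
Product: 25 methyl (3R)-3-[(2S,3R)-5-hydroxy-7-methoxy-2,3-dimethyl-6-(3-methylbut-2-en-1-yl)-4-oxochroman-8-yl]-3-phenylpropanoate
Conditions: [RhCl(C2H4)2]2 (2.5 mol%), (1S,4S)-2,5-diphenylbicyclo[2.2.2]octa-2,5-diene (5.5 mol%), KOH (10 mol%), dioxane/H2O 10:1, 40 °C
Reagents that add atoms: none
Why: Hayashi–Miyaura asymmetric 1,4-addition, in which a phenylrhodium–diene species inserts the enoate and is hydrolysed; the benzylic centre is set by the chiral diene, the (S,S) ligand being expected from the enantioface model of diene–rhodium catalysts to deliver phenyl to the Si face of C-β (the R product), a sense to be confirmed on the first run with the antipodal diene held in reserve.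

Step 15
Reactants: 25 methyl (3R)-3-[(2S,3R)-5-hydroxy-7-methoxy-2,3-dimethyl-6-(3-methylbut-2-en-1-yl)-4-oxochroman-8-yl]-3-phenylpropanoate
Product: 26 (3R)-3-[(2S,3R)-5-hydroxy-7-methoxy-2,3-dimethyl-6-(3-methylbut-2-en-1-yl)-4-oxochroman-8-yl]-3-phenylpropanoic acid
Conditions: Me3SnOH, ClCH2CH2Cl, 70 °C; 0.1 M HCl work-up
Reagents that add atoms: trimethyltin hydroxide, C[Sn](C)(C)O
Why: Ester cleavage with Me3SnOH is close to neutral and should therefore avoid epimerisation at C3 and retro-oxa-Michael opening of ring C, which aqueous hydroxide would risk.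

**Compound list**

1 | (R)-4-benzyl-3-propionyloxazolidin-2-one | CCC(=O)N1[C@H](Cc2ccccc2)COC1=O | starting material
2 | acetaldehyde | CC=O | starting material
3 | (4R)-4-benzyl-3-[(2R,3S)-3-hydroxy-2-methylbutanoyl]oxazolidin-2-one | O[C@@H](C)[C@@H](C)C(=O)N1[C@H](Cc2ccccc2)COC1=O | intermediate
4 | (2S,3S)-2-methylbutane-1,3-diol | O[C@@H](C)[C@@H](C)CO | intermediate
5 | (2S,3S)-4-[(tert-butyldiphenylsilyl)oxy]-3-methylbutan-2-ol | O[C@@H](C)[C@@H](C)CO[Si](c1ccccc1)(c1ccccc1)C(C)(C)C | intermediate
6 | trichloroethylene | ClC=C(Cl)Cl | starting material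
7 | tert-butyl{[(2S,3S)-3-{[(E)-1,2-dichloroethenyl]oxy}-2-methylbutyl]oxy}diphenylsilane | Cl/C=C(/Cl)O[C@@H](C)[C@@H](C)CO[Si](c1ccccc1)(c1ccccc1)C(C)(C)C | intermediate (not isolated)
8 | ({(2S,3S)-4-[(tert-butyldiphenylsilyl)oxy]-3-methylbutan-2-yl}oxy)ethynyllithium | [Li]C#CO[C@@H](C)[C@@H](C)CO[Si](c1ccccc1)(c1ccccc1)C(C)(C)C | intermediate (not isolated)
9 | tert-butyl{[(2S,3S)-3-(ethynyloxy)-2-methylbutyl]oxy}diphenylsilane | C#CO[C@@H](C)[C@@H](C)CO[Si](c1ccccc1)(c1ccccc1)C(C)(C)C | intermediate
10 | (2S,3S)-3-(ethynyloxy)-2-methylbutan-1-ol | C#CO[C@@H](C)[C@@H](C)CO | intermediate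
11 | (2R,3S)-3-(ethynyloxy)-2-methylbutanal | C#CO[C@@H](C)[C@@H](C)C=O | intermediate
12 | 2-chloro-1,1-dimethoxyethane (chloroacetaldehyde dimethyl acetal) | COC(CCl)OC | starting material
13 | lithium methoxyacetylide | [Li]C#COC | intermediate (not isolated)
14 | (3RS,4S,5S)-5-(ethynyloxy)-1-methoxy-4-methylhex-1-yn-3-ol | C#CO[C@@H](C)[C@@H](C)C(O)C#COC | intermediate
15 | (4R,5S)-5-(ethynyloxy)-1-methoxy-4-methylhex-1-yn-3-one | C#CO[C@@H](C)[C@@H](C)C(=O)C#COC | intermediate
16 | prenyl bromide (1-bromo-3-methylbut-2-ene) | CC(C)=CCBr | starting material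
17 | sodium methoxyacetylide | [Na]C#COC | intermediate (not isolated)
18 | 1-methoxy-5-methylhex-4-en-1-yne | COC#CCC=C(C)C | intermediate
19 | (2S,3R)-5,7-dimethoxy-2,3-dimethyl-6-(3-methylbut-2-en-1-yl)chroman-4-one | COc1cc2O[C@@H](C)[C@@H](C)C(=O)c2c(OC)c1CC=C(C)C | intermediate
20 | (2S,3R)-5-hydroxy-7-methoxy-2,3-dimethyl-6-(3-methylbut-2-en-1-yl)chroman-4-one | COc1cc2O[C@@H](C)[C@@H](C)C(=O)c2c(O)c1CC=C(C)C | intermediate
21 | (2S,3R)-5-hydroxy-7-methoxy-2,3-dimethyl-6-(3-methylbut-2-en-1-yl)-4-oxochromane-8-carbaldehyde | COc1c(C=O)c2O[C@@H](C)[C@@H](C)C(=O)c2c(O)c1CC=C(C)C | intermediate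
22 | methyl (triphenylphosphoranylidene)acetate | COC(=O)C=P(c1ccccc1)(c1ccccc1)c1ccccc1 | starting material
23 | methyl (E)-3-[(2S,3R)-5-hydroxy-7-methoxy-2,3-dimethyl-6-(3-methylbut-2-en-1-yl)-4-oxochroman-8-yl]prop-2-enoate | COC(=O)/C=C/c1c(OC)c(CC=C(C)C)c(O)c2c1O[C@@H](C)[C@@H](C)C2=O | intermediate
24 | phenylboronic acid | OB(O)c1ccccc1 | starting material
25 | methyl (3R)-3-[(2S,3R)-5-hydroxy-7-methoxy-2,3-dimethyl-6-(3-methylbut-2-en-1-yl)-4-oxochroman-8-yl]-3-phenylpropanoate | COC(=O)C[C@H](c1ccccc1)c1c(OC)c(CC=C(C)C)c(O)c2c1O[C@@H](C)[C@@H](C)C2=O | intermediate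
26 | (3R)-3-[(2S,3R)-5-hydroxy-7-methoxy-2,3-dimethyl-6-(3-methylbut-2-en-1-yl)-4-oxochroman-8-yl]-3-phenylpropanoic acid | COc1c(CC=C(C)C)c(O)c2c(c1[C@H](CC(=O)O)c1ccccc1)O[C@@H](C)[C@@H](C)C2=O | target

**Step count and risks**

Total step count: 15. Longest linear sequence: 14 (steps 1–8 and 10–15); step 9 is a one-step branch.

Steps most likely to fail:

1. Step 10. The methoxyalkyne may insert in the reversed orientation; homo-coupling of the diyne or trimerisation of 18 may outrun the cross-cycloaddition; the alkynyl ethers may be hydrated or lose ketene by retro-ene reaction on the Lewis-acidic cationic rhodium. The fallback uses known chemistry, sets out from 5 and returns at 19. Alcohol 5 is coupled with 1-iodo-3,5-dimethoxybenzene (CuI, 3,4,7,8-tetramethyl-1,10-phenanthroline, Cs2CO3, toluene, 110 °C; Ullmann-type etherification with retention at the carbinol carbon) to give tert-butyl{[(2S,3S)-3-(3,5-dimethoxyphenoxy)-2-methylbutyl]oxy}diphenylsilane F1. Directed lithiation between the two methoxy groups (n-BuLi, THF, 0 °C) and alkylation with 16 give tert-butyl{[(2S,3S)-3-[3,5-dimethoxy-4-(3-methylbut-2-en-1-yl)phenoxy]-2-methylbutyl]oxy}diphenylsilane F2. Bu4NF then frees (2S,3S)-3-[3,5-dimethoxy-4-(3-methylbut-2-en-1-yl)phenoxy]-2-methylbutan-1-ol F3. Dess–Martin oxidation gives (2R,3S)-3-[3,5-dimethoxy-4-(3-methylbut-2-en-1-yl)phenoxy]-2-methylbutanal F4, and Pinnick oxidation (NaClO2, NaH2PO4, 2-methylbut-2-ene) gives (2R,3S)-3-[3,5-dimethoxy-4-(3-methylbut-2-en-1-yl)phenoxy]-2-methylbutanoic acid F5. Treatment with (CF3CO)2O in CH2Cl2 at 0 °C forms (2R,3S)-3-[3,5-dimethoxy-4-(3-methylbut-2-en-1-yl)phenoxy]-2-methylbutanoic trifluoroacetic anhydride F6, which should undergo intramolecular Friedel–Crafts acylation at either of the two equivalent ortho positions to give 19.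

2. Step 14. Insertion into the β-aryl acrylate, whose aryl group is substituted at both ortho positions, may be slow; protodeboronation may consume the boronic acid; phenoxide donation may deactivate the enoate; facial selectivity may be poor or reversed. The fallback sets out from 21 and returns at 26. Horner–Wadsworth–Emmons olefination of 21 with (S)-3-[(diethoxyphosphoryl)acetyl]-4-phenyloxazolidin-2-one (LiCl, i-Pr2NEt, MeCN; Masamune–Roush conditions) gives (S)-3-{(E)-3-[(2S,3R)-5-hydroxy-7-methoxy-2,3-dimethyl-6-(3-methylbut-2-en-1-yl)-4-oxochroman-8-yl]prop-2-enoyl}-4-phenyloxazolidin-2-one F7. Conjugate addition of PhMgBr/CuBr·SMe2 (THF, −40 °C), anti to the 4-phenyl group of the chelated s-cis imide, should give (S)-3-{(3R)-3-[(2S,3R)-5-hydroxy-7-methoxy-2,3-dimethyl-6-(3-methylbut-2-en-1-yl)-4-oxochroman-8-yl]-3-phenylpropanoyl}-4-phenyloxazolidin-2-one F8. LiOH/H2O2 (THF/H2O, 0 °C) then releases 26.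

3. Step 12. The Vilsmeier reagent may attack the enolisable ketone (epimerisation at C3 or chlorovinyl formation), or the acid generated may cyclise the prenyl group onto the 5-hydroxyl. The fallback sets out from 20 and returns at 23, bypassing the aldehyde. Bromination para to the phenol with N-bromosuccinimide (CH2Cl2, −78 °C) gives (2S,3R)-8-bromo-5-hydroxy-7-methoxy-2,3-dimethyl-6-(3-methylbut-2-en-1-yl)chroman-4-one F9. A Mizoroki–Heck reaction with methyl acrylate (Pd(P(t-Bu)3)2, Cy2NMe, dioxane, 50 °C) should then give 23.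

**Further compounds**

F1 | step 10 | tert-butyl{[(2S,3S)-3-(3,5-dimethoxyphenoxy)-2-methylbutyl]oxy}diphenylsilane | COc1cc(OC)cc(O[C@@H](C)[C@@H](C)CO[Si](c2ccccc2)(c2ccccc2)C(C)(C)C)c1
F2 | step 10 | tert-butyl{[(2S,3S)-3-[3,5-dimethoxy-4-(3-methylbut-2-en-1-yl)phenoxy]-2-methylbutyl]oxy}diphenylsilane | COc1cc(O[C@@H](C)[C@@H](C)CO[Si](c2ccccc2)(c2ccccc2)C(C)(C)C)cc(OC)c1CC=C(C)C
F3 | step 10 | (2S,3S)-3-[3,5-dimethoxy-4-(3-methylbut-2-en-1-yl)phenoxy]-2-methylbutan-1-ol | COc1cc(O[C@@H](C)[C@@H](C)CO)cc(OC)c1CC=C(C)C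
F4 | step 10 | (2R,3S)-3-[3,5-dimethoxy-4-(3-methylbut-2-en-1-yl)phenoxy]-2-methylbutanal | COc1cc(O[C@@H](C)[C@@H](C)C=O)cc(OC)c1CC=C(C)C
F5 | step 10 | (2R,3S)-3-[3,5-dimethoxy-4-(3-methylbut-2-en-1-yl)phenoxy]-2-methylbutanoic acid | COc1cc(O[C@@H](C)[C@@H](C)C(=O)O)cc(OC)c1CC=C(C)C
F6 | step 10 | (2R,3S)-3-[3,5-dimethoxy-4-(3-methylbut-2-en-1-yl)phenoxy]-2-methylbutanoic trifluoroacetic anhydride | COc1cc(O[C@@H](C)[C@@H](C)C(=O)OC(=O)C(F)(F)F)cc(OC)c1CC=C(C)C
F7 | step 14 | (S)-3-{(E)-3-[(2S,3R)-5-hydroxy-7-methoxy-2,3-dimethyl-6-(3-methylbut-2-en-1-yl)-4-oxochroman-8-yl]prop-2-enoyl}-4-phenyloxazolidin-2-one | O=C(/C=C/c1c(OC)c(CC=C(C)C)c(O)c2c1O[C@@H](C)[C@@H](C)C2=O)N1[C@@H](c2ccccc2)COC1=O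
F8 | step 14 | (S)-3-{(3R)-3-[(2S,3R)-5-hydroxy-7-methoxy-2,3-dimethyl-6-(3-methylbut-2-en-1-yl)-4-oxochroman-8-yl]-3-phenylpropanoyl}-4-phenyloxazolidin-2-one | O=C(C[C@H](c1ccccc1)c1c(OC)c(CC=C(C)C)c(O)c2c1O[C@@H](C)[C@@H](C)C2=O)N1[C@@H](c2ccccc2)COC1=O
F9 | step 12 | (2S,3R)-8-bromo-5-hydroxy-7-methoxy-2,3-dimethyl-6-(3-methylbut-2-en-1-yl)chroman-4-one | COc1c(Br)c2O[C@@H](C)[C@@H](C)C(=O)c2c(O)c1CC=C(C)C
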